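**Retrosynthetic overview**

1. The target comes from its tris-MOM ether by a final global acid deprotection.
2. The C2–aryl bond and the (2S) centre come from a rhodium-catalysed asymmetric 1,4-addition of 2,5-bis(methoxymethoxy)phenylboronic acid (ring B, from hydroquinone) to an 8-lavandulylchromone.
3. The C1″–C2″ bond, the isopropenyl group and the (2″R) centre come from the proposed copper-catalysed enantioselective SN2′ benzylation: a chromen-8-ylmethylzinc chloride plus (E)-2,6-dimethylhepta-2,5-dienyl diethyl phosphate (from isoprene monoxide and isobutenyl Grignard).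
4. The benzylic zinc reagent comes from an 8-iodochromone (Stille hydroxymethylation, chlorination), itself from 2′,6′-dihydroxy-4′-methoxyacetophenone (mono-MOM, ortho-iodination, enaminone annulation).
5. Ring order: ring A is bought; ring C is closed on it as a chromone before the side chain is built; ring B is attached last, which turns the chromone into the chromanone.

Assumption: the ligand antipode named for step 11 is the one expected to give the drawn configuration; if a first run shows the opposite sense, the mirror-image ligand is used and nothing else changes. In step 8 the face is chosen by the ligand enantiomer, and the sense is checked against material from the auxiliary-based fallback.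

Ligand A: the carbene trans-4,5-diphenyl-1-(2,4,6-trimethylphenyl)-3-(2-sulfonatophenyl)imidazolidin-2-ylidene, generated from its imidazolinium sulfonate zwitterion (ligand A·H).
Ligand B: (S)-6,6′-dimethoxy-2,2′-bis[bis(3,4,5-trifluorophenyl)phosphino]-1,1′-biphenyl.

**Route**

Step 1
Reactants: 1 1-(2,6-dihydroxy-4-methoxyphenyl)ethan-1-one
Product: 2 1-[2-hydroxy-4-methoxy-6-(methoxymethoxy)phenyl]ethan-1-one
Conditions: MOMCl (1.1 equiv), i-Pr2NEt, CH2Cl2, 0 °C to rt
Reagents that add atoms: chloromethyl methyl ether, COCCl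
Why: Phenol O-alkylation (MOM protection) of a symmetric diol stops at the mono-ether because the remaining OH is locked in a strong hydrogen bond to the acetyl carbonyl.

Step 2
Reactants: 2 1-[2-hydroxy-4-methoxy-6-(methoxymethoxy)phenyl]ethan-1-one
Product: 3 1-[2-hydroxy-3-iodo-4-methoxy-6-(methoxymethoxy)phenyl]ethan-1-one
Conditions: BnNMe3·ICl2 (1.05 equiv), NaHCO3, CH2Cl2/MeOH, rt
Reagents that add atoms: benzyltrimethylammonium dichloroiodate, C[N+](C)(C)Cc1ccccc1.Cl[I-]Cl
Why: Electrophilic aromatic iodination goes to the free position ortho to the chelated phenol (the site between the two ether groups is more hindered), as is usual for 2-hydroxy-4,6-dialkoxyacetophenones, and the bicarbonate buffer keeps the MOM ether intact.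

Step 3
Reactants: 3 1-[2-hydroxy-3-iodo-4-methoxy-6-(methoxymethoxy)phenyl]ethan-1-one
Product: 5 8-iodo-7-methoxy-5-(methoxymethoxy)-4H-chromen-4-one, via enaminone 4 (not isolated)
Conditions: Me2NCH(OMe)2, toluene, 95 °C; then AcOH, 60 °C
Reagents that add atoms: N,N-dimethylformamide dimethyl acetal, COC(OC)N(C)C
Why: Condensation at the acetyl methyl gives the enaminone, and intramolecular oxa-Michael addition with loss of dimethylamine (enaminone route to chromones) closes ring C through the only free phenol, which fixes iodine at C8.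

Step 4
Reactants: 5 8-iodo-7-methoxy-5-(methoxymethoxy)-4H-chromen-4-one
Product: 6 8-(hydroxymethyl)-7-methoxy-5-(methoxymethoxy)-4H-chromen-4-one
Conditions: Bu3SnCH2OH (1.5 equiv), Pd(PPh3)4 (5 mol %), 1,4-dioxane, 95 °C
Reagents that add atoms: (tributylstannyl)methanol, CCCC[Sn](CCCC)(CCCC)CO
Why: Stille coupling in which the α-oxygenated CH2OH group transfers from tin faster than butyl, under neutral conditions that spare the chromone and the MOM ether.

Step 5
Reactants: 6 8-(hydroxymethyl)-7-methoxy-5-(methoxymethoxy)-4H-chromen-4-one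
Product: 7 8-(chloromethyl)-7-methoxy-5-(methoxymethoxy)-4H-chromen-4-one
Conditions: PPh3, NCS (premixed), CH2Cl2, −20 to 0 °C; used at once
Reagents that add atoms: N-chlorosuccinimide, O=C1CCC(=O)N1Cl
Why: Appel-type chlorination through the alkoxyphosphonium salt converts the benzylic alcohol to the chloride without acid, so the MOM ether and the activated benzylic position survive.

Step 6
Reactants: 8 2-methyl-2-vinyloxirane (racemic isoprene monoxide); 9 (2-methylprop-1-en-1-yl)magnesium bromide
Product: 10 (2E)-2,6-dimethylhepta-2,5-dien-1-ol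
Conditions: CuI (5 mol %), THF, −40 to −20 °C
Reagents that add atoms: none
Why: Copper-catalysed SN2′ opening of a vinyl epoxide by a Grignard reagent attacks the vinyl terminus and gives mainly the E trisubstituted allylic alcohol (about 9:1; the Z isomer is removed on AgNO3-impregnated silica), and the epoxide stereocentre is destroyed.

Step 7
Reactants: 10 (2E)-2,6-dimethylhepta-2,5-dien-1-ol
Product: 11 diethyl (2E)-2,6-dimethylhepta-2,5-dien-1-yl phosphate
Conditions: ClP(O)(OEt)2, pyridine, DMAP (cat.), CH2Cl2, 0 °C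
Reagents that add atoms: diethyl chlorophosphate, CCOP(=O)(Cl)OCC
Why: O-Phosphorylation of a primary allylic alcohol installs the leaving group without touching the alkene geometry.

Step 8
Reactants: 7 8-(chloromethyl)-7-methoxy-5-(methoxymethoxy)-4H-chromen-4-one; 11 diethyl (2E)-2,6-dimethylhepta-2,5-dien-1-yl phosphate
Product: 13 7-methoxy-5-(methoxymethoxy)-8-[(2R)-5-methyl-2-(prop-1-en-2-yl)hex-4-en-1-yl]-4H-chromen-4-one, via benzylzinc chloride 12 (not isolated)
Conditions: Zn, LiCl, THF, 25 °C; then 11 (1.2 equiv), CuCl (5 mol %), ligand A·H (5.5 mol %, the antipode that gives the 2″R product), NaOt-Bu (6 mol %), THF, −30 °C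
Reagents that add atoms: none
Why: Proposed new method: copper-catalysed enantioselective SN2′ allylic benzylation with a functionalized benzylzinc chloride, in which zinc inserts into the activated benzylic C–Cl bond, the benzyl group transmetalates to carbene-bound monovalent copper, the zinc ion bridges the ligand sulfonate and the phosphate P=O so that copper adds anti to the leaving group on the Si face of C3 of the E-alkene, and the trivalent copper σ-allyl species reductively eliminates before it equilibrates, so that the C1″–C2″ bond, the isopropenyl group and the (2″R) centre form in one event while the 2-methyl group and the bulky carbene disfavour α-attack and the mild organozinc leaves the chromone enone alone; the closest known reaction type is the copper–carbene or copper–phosphoramidite catalysed enantioselective SN2′ alkylation of 2-methyl-substituted allylic phosphates and chlorides with dialkylzinc and Grignard reagents, which has not been shown for benzylic zinc halides.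

Step 9
Reactants: 14 benzene-1,4-diol (hydroquinone)
Product: 15 1,4-bis(methoxymethoxy)benzene
Conditions: MOMCl (2.4 equiv), i-Pr2NEt, DMF, 0 °C to rt
Reagents that add atoms: chloromethyl methyl ether, COCCl
Why: Double phenol O-alkylation gives the bis-MOM ether, whose acetal oxygens later direct lithiation.

Step 10
Reactants: 15 1,4-bis(methoxymethoxy)benzene
Product: 18 [2,5-bis(methoxymethoxy)phenyl]boronic acid, via aryllithium 16 (not isolated), via lithium triisopropoxyborate 17 (not isolated)
Conditions: n-BuLi, THF, 0 °C; B(Oi-Pr)3, −78 °C to rt; H2O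
Reagents that add atoms: triisopropyl borate, CC(C)OB(OC(C)C)OC(C)C; water, O
Why: Directed ortho-metalation by the MOM ether followed by borylation and hydrolysis gives a single boronic acid because all four ring positions of the substrate are equivalent.

Step 11
Reactants: 13 7-methoxy-5-(methoxymethoxy)-8-[(2R)-5-methyl-2-(prop-1-en-2-yl)hex-4-en-1-yl]-4H-chromen-4-one; 18 [2,5-bis(methoxymethoxy)phenyl]boronic acid
Product: 19 (2S)-2-[2,5-bis(methoxymethoxy)phenyl]-7-methoxy-5-(methoxymethoxy)-8-[(2R)-5-methyl-2-(prop-1-en-2-yl)hex-4-en-1-yl]-2,3-dihydro-4H-chromen-4-one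
Conditions: [Rh(OH)(cod)]2 (2.5 mol %), ligand B (5.5 mol %), 18 (2.5 equiv), toluene/H2O 10:1, 30 °C
Reagents that add atoms: none
Why: Hayashi–Miyaura rhodium-catalysed asymmetric 1,4-addition of an arylboronic acid to a chromone, in which the aryl–rhodium complex of the electron-poor (S)-bisphosphine inserts C2=C3 from one face to set (2S) under catalyst control (same facial model as for six-membered cyclic enones), and the base-free conditions avoid retro-oxa-Michael racemization.

Step 12
Reactants: 19 (2S)-2-[2,5-bis(methoxymethoxy)phenyl]-7-methoxy-5-(methoxymethoxy)-8-[(2R)-5-methyl-2-(prop-1-en-2-yl)hex-4-en-1-yl]-2,3-dihydro-4H-chromen-4-one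
Product: 20 (2S)-2-(2,5-dihydroxyphenyl)-5-hydroxy-7-methoxy-8-[(2R)-5-methyl-2-(prop-1-en-2-yl)hex-4-en-1-yl]-2,3-dihydro-4H-chromen-4-one
Conditions: HCl (1.25 M in MeOH), THF, 35 °C
Reagents that add atoms: none
Why: Acid-catalysed methanolysis of the three aryl MOM acetals is much faster than protonation of the isolated alkenes or ring opening at C2, and the 7-methoxy group leaves no free phenol next to the side chain that could cyclize onto it.

**Compound list**

1 | 1-(2,6-dihydroxy-4-methoxyphenyl)ethan-1-one | CC(=O)c1c(O)cc(OC)cc1O | starting material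
2 | 1-[2-hydroxy-4-methoxy-6-(methoxymethoxy)phenyl]ethan-1-one | CC(=O)c1c(O)cc(OC)cc1OCOC | intermediate
3 | 1-[2-hydroxy-3-iodo-4-methoxy-6-(methoxymethoxy)phenyl]ethan-1-one | CC(=O)c1c(O)c(I)c(OC)cc1OCOC | intermediate
4 | (2E)-3-(dimethylamino)-1-[2-hydroxy-3-iodo-4-methoxy-6-(methoxymethoxy)phenyl]prop-2-en-1-one (enaminone) | CN(C)/C=C/C(=O)c1c(O)c(I)c(OC)cc1OCOC | intermediate
5 | 8-iodo-7-methoxy-5-(methoxymethoxy)-4H-chromen-4-one | O=C1C=COc2c1c(OCOC)cc(OC)c2I | intermediate
6 | 8-(hydroxymethyl)-7-methoxy-5-(methoxymethoxy)-4H-chromen-4-one | O=C1C=COc2c1c(OCOC)cc(OC)c2CO | intermediate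
7 | 8-(chloromethyl)-7-methoxy-5-(methoxymethoxy)-4H-chromen-4-one | O=C1C=COc2c1c(OCOC)cc(OC)c2CCl | intermediate
8 | 2-methyl-2-vinyloxirane (racemic) | C=CC1(C)CO1 | starting material
9 | (2-methylprop-1-en-1-yl)magnesium bromide | CC(C)=C[Mg]Br | starting material
10 | (2E)-2,6-dimethylhepta-2,5-dien-1-ol | CC(C)=CC/C=C(C)/CO | intermediate
11 | diethyl (2E)-2,6-dimethylhepta-2,5-dien-1-yl phosphate | CCOP(=O)(OCC)OC/C(C)=C/CC=C(C)C | intermediate
12 | {[7-methoxy-5-(methoxymethoxy)-4-oxo-4H-chromen-8-yl]methyl}zinc chloride (benzylzinc chloride) | O=C1C=COc2c1c(OCOC)cc(OC)c2C[Zn]Cl | intermediate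
13 | 7-methoxy-5-(methoxymethoxy)-8-[(2R)-5-methyl-2-(prop-1-en-2-yl)hex-4-en-1-yl]-4H-chromen-4-one | C=C(C)[C@H](CC=C(C)C)Cc1c(OC)cc(OCOC)c2c1OC=CC2=O | intermediate
14 | benzene-1,4-diol (hydroquinone) | Oc1ccc(O)cc1 | starting material
15 | 1,4-bis(methoxymethoxy)benzene | COCOc1ccc(OCOC)cc1 | intermediate
16 | [2,5-bis(methoxymethoxy)phenyl]lithium (aryllithium) | [Li]c1cc(OCOC)ccc1OCOC | intermediate
17 | lithium [2,5-bis(methoxymethoxy)phenyl]tri(propan-2-yloxy)borate (lithium triisopropoxyborate) | [Li+].CC(C)O[B-](OC(C)C)(OC(C)C)c1cc(OCOC)ccc1OCOC | intermediate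
18 | [2,5-bis(methoxymethoxy)phenyl]boronic acid | OB(O)c1cc(OCOC)ccc1OCOC | intermediate
19 | (2S)-2-[2,5-bis(methoxymethoxy)phenyl]-7-methoxy-5-(methoxymethoxy)-8-[(2R)-5-methyl-2-(prop-1-en-2-yl)hex-4-en-1-yl]-2,3-dihydro-4H-chromen-4-one | C=C(C)[C@H](CC=C(C)C)Cc1c(OC)cc(OCOC)c2c1O[C@H](c1cc(OCOC)ccc1OCOC)CC2=O | intermediate
20 | (2S)-2-(2,5-dihydroxyphenyl)-5-hydroxy-7-methoxy-8-[(2R)-5-methyl-2-(prop-1-en-2-yl)hex-4-en-1-yl]-2,3-dihydro-4H-chromen-4-one | C=C(C)[C@H](CC=C(C)C)Cc1c(OC)cc(O)c2c1O[C@H](c1cc(O)ccc1O)CC2=O | target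

**Step count and risks**

Total steps: 12. Longest linear sequence: 8 steps (steps 1, 2, 3, 4, 5, 8, 11, 12; 1 → 2 → 3 → 5 → 6 → 7 → 13 → 19 → 20).

Three steps most likely to fail:

Step 8 (the proposed new step). The risks are poor SN2′ against SN2 selectivity or low enantioselectivity with a benzylic zinc halide, Wurtz coupling of 7 during zinc insertion, and copper-mediated addition to the chromone. The fallback uses known chemistry only, sets out from 5 and comes back to the route at 13. (4S)-4-Benzyl-1,3-oxazolidin-2-one is N-acylated (n-BuLi, THF, −78 °C; 3-methylbut-2-enoyl chloride) to (4S)-4-benzyl-3-(3-methylbut-2-enoyl)-1,3-oxazolidin-2-one F1. Deconjugative α-alkylation (NaN(SiMe3)2, THF, −78 °C; prenyl bromide), with the electrophile entering anti to the benzyl group of the chelated Z-dienolate, gives (4S)-4-benzyl-3-[(2S)-5-methyl-2-(prop-1-en-2-yl)hex-4-enoyl]-1,3-oxazolidin-2-one F2. LiBH4 (Et2O, MeOH, 0 °C) gives (2S)-5-methyl-2-(prop-1-en-2-yl)hex-4-en-1-ol F3 and returns the auxiliary. I2, PPh3 and imidazole (CH2Cl2, 0 °C) give (3S)-3-(iodomethyl)-2,6-dimethylhepta-1,5-diene F4. Iodine–lithium exchange (t-BuLi, Et2O, −78 °C) gives [(2S)-5-methyl-2-(prop-1-en-2-yl)hex-4-en-1-yl]lithium F5, which ZnCl2 converts to [(2S)-5-methyl-2-(prop-1-en-2-yl)hex-4-en-1-yl]zinc chloride F6. Negishi coupling of F6 with 5 (Pd(OAc)2, SPhos, THF, 40 °C) gives 13; the descriptor changes from S to R only because the CIP rank of the CH2 arm changes. The same material also serves to assign the configuration of 13 from step 8.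

Step 11. The risks are slow insertion and protodeboronation of the ortho-substituted, electron-rich boronic acid at a hindered chromone, and incomplete facial control. The fallback sets out from 13 (with the aldehyde partner drawn from 15 through 16) and comes back at 19. Alkaline cleavage of 13 (KOH, EtOH/H2O, 70 °C; loss of C2 as formate) gives 1-{2-hydroxy-4-methoxy-6-(methoxymethoxy)-3-[(2R)-5-methyl-2-(prop-1-en-2-yl)hex-4-en-1-yl]phenyl}ethan-1-one F7. Aryllithium 16 is quenched with DMF to give 2,5-bis(methoxymethoxy)benzaldehyde F8. Claisen–Schmidt condensation of F7 with F8 (KOH, EtOH, rt) gives (2E)-3-[2,5-bis(methoxymethoxy)phenyl]-1-{2-hydroxy-4-methoxy-6-(methoxymethoxy)-3-[(2R)-5-methyl-2-(prop-1-en-2-yl)hex-4-en-1-yl]phenyl}prop-2-en-1-one F9. Oxa-Michael ring closure (NaOAc, EtOH, reflux) gives 19 together with (2R)-2-[2,5-bis(methoxymethoxy)phenyl]-7-methoxy-5-(methoxymethoxy)-8-[(2R)-5-methyl-2-(prop-1-en-2-yl)hex-4-en-1-yl]-2,3-dihydro-4H-chromen-4-one F10. The two epimers are separated by preparative HPLC on a chiral stationary phase, and F10 is recycled by base equilibration through F9.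

Step 4. The risks are sluggish coupling at the di-ortho-substituted iodide, competing butyl transfer and protodeiodination. The fallback sets out from 5 and comes back at 6. Palladium-catalysed reductive carbonylation of 5 (PdCl2(PPh3)2, CO 1 atm, HCO2Na, DMF, 90 °C) gives 7-methoxy-5-(methoxymethoxy)-4-oxo-4H-chromene-8-carbaldehyde F11, and chemoselective reduction of the aldehyde (NaBH(OAc)3, THF, rt) gives 6.

**Further compounds**

F1 | step 8 | (4S)-4-benzyl-3-(3-methylbut-2-enoyl)-1,3-oxazolidin-2-one | CC(C)=CC(=O)N1[C@@H](Cc2ccccc2)COC1=O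
F2 | step 8 | (4S)-4-benzyl-3-[(2S)-5-methyl-2-(prop-1-en-2-yl)hex-4-enoyl]-1,3-oxazolidin-2-one | C=C(C)[C@H](CC=C(C)C)C(=O)N1[C@@H](Cc2ccccc2)COC1=O
F3 | step 8 | (2S)-5-methyl-2-(prop-1-en-2-yl)hex-4-en-1-ol | C=C(C)[C@H](CC=C(C)C)CO
F4 | step 8 | (3S)-3-(iodomethyl)-2,6-dimethylhepta-1,5-diene | C=C(C)[C@H](CC=C(C)C)CI
F5 | step 8 | [(2S)-5-methyl-2-(prop-1-en-2-yl)hex-4-en-1-yl]lithium | C=C(C)[C@H](CC=C(C)C)C[Li]
F6 | step 8 | [(2S)-5-methyl-2-(prop-1-en-2-yl)hex-4-en-1-yl]zinc chloride | C=C(C)[C@H](CC=C(C)C)C[Zn]Cl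
F7 | step 11 | 1-{2-hydroxy-4-methoxy-6-(methoxymethoxy)-3-[(2R)-5-methyl-2-(prop-1-en-2-yl)hex-4-en-1-yl]phenyl}ethan-1-one | C=C(C)[C@H](CC=C(C)C)Cc1c(OC)cc(OCOC)c(C(C)=O)c1O
F8 | step 11 | 2,5-bis(methoxymethoxy)benzaldehyde | O=Cc1cc(OCOC)ccc1OCOC
F9 | step 11 | (2E)-3-[2,5-bis(methoxymethoxy)phenyl]-1-{2-hydroxy-4-methoxy-6-(methoxymethoxy)-3-[(2R)-5-methyl-2-(prop-1-en-2-yl)hex-4-en-1-yl]phenyl}prop-2-en-1-one | C=C(C)[C@H](CC=C(C)C)Cc1c(OC)cc(OCOC)c(C(=O)/C=C/c2cc(OCOC)ccc2OCOC)c1O
F10 | step 11 | (2R)-2-[2,5-bis(methoxymethoxy)phenyl]-7-methoxy-5-(methoxymethoxy)-8-[(2R)-5-methyl-2-(prop-1-en-2-yl)hex-4-en-1-yl]-2,3-dihydro-4H-chromen-4-one | C=C(C)[C@H](CC=C(C)C)Cc1c(OC)cc(OCOC)c2c1O[C@@H](c1cc(OCOC)ccc1OCOC)CC2=O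
F11 | step 4 | 7-methoxy-5-(methoxymethoxy)-4-oxo-4H-chromene-8-carbaldehyde | O=Cc1c(OC)cc(OCOC)c2c1OC=CC2=O
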